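## Retrosynthetic overview

1. The target acid comes from its 2-(trimethylsilyl)ethyl ester, which is assembled by a catalytic asymmetric Ni/Cr (Nozaki–Hiyama–Kishi) union of a tetrahydropyran aldehyde (fragment A) with a C13 2-iodo-1,5,9-triene (fragment B, from geraniol); this union sets the carbinol centre.
2. Fragment A comes from a trans-2,5-disubstituted tetrahydropyran-2-acetate by α-methylenation and selective ozonolysis of a butenyl arm.
3. The only ring (the tetrahydropyran) is closed by an intramolecular oxa-Michael addition of a δ-hydroxy enoate, made by Wittig reaction of a lactol with a silylethyl ylide (fragment C); C2 is set here under thermodynamic control.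
4. The lactol comes from an Evans titanium-enolate Michael addition of an N-hexenoyl oxazolidinone to acrylonitrile (sets C5), followed by LiBH4 and i-Bu2AlH reductions.

Assumption: in the fragment union the (S)-configured oxazoline sulfonamide ligand is taken to direct the alkenyl group to the Si face of the aldehyde; if a first run (Mosher ester check) shows the opposite sense, its mirror image is used.

## Fragment C (ylide)

Step 1
Reactants: 1 2-(trimethylsilyl)ethanol; 2 bromoacetyl bromide
Product: 3 2-(trimethylsilyl)ethyl 2-bromoacetate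
Conditions: pyridine, CH2Cl2, 0 °C
Reagents that add atoms: none
Why: Nucleophilic acyl substitution of the primary alcohol on the acyl bromide, which is far more reactive than the alkyl bromide.

Step 2
Reactants: 3 2-(trimethylsilyl)ethyl 2-bromoacetate
Product: 5 2-(trimethylsilyl)ethyl 2-(triphenylphosphoranylidene)acetate, via phosphonium bromide 4 (not isolated)
Conditions: PPh3, toluene, rt; then 1 M aq. NaOH, CH2Cl2, 0 °C
Reagents that add atoms: triphenylphosphine, c1ccc(cc1)P(c1ccccc1)c1ccccc1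
Why: SN2 quaternisation of the phosphine by the α-bromo ester and deprotonation give the stabilised Wittig ylide.

## Fragment B (alkenyl iodide)

Step 3
Reactants: 6 geraniol
Product: 7 geranyl bromide [(2E)-1-bromo-3,7-dimethylocta-2,6-diene]
Conditions: PBr3 (0.4 equiv), Et2O, −10 °C; used at once
Reagents that add atoms: phosphorus tribromide, BrP(Br)Br
Why: Low-temperature SN2 bromination of the primary allylic alcohol through its phosphite ester keeps the E double bond in place.

Step 4
Reactants: 7 geranyl bromide; 8 trimethyl(prop-1-yn-1-yl)silane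
Product: 10 [(5E)-6,10-dimethylundeca-5,9-dien-1-yn-1-yl]trimethylsilane, via lithiated silylpropyne 9 (not isolated)
Conditions: 8, n-BuLi, THF, −78 to −20 °C; then 7, −78 °C to rt
Reagents that add atoms: none
Why: Propargylic lithiation followed by SN2 alkylation at the primary allylic bromide; the silyl group blocks the alkyne terminus and favours the propargyl over the allenyl product.

Step 5
Reactants: 10 [(5E)-6,10-dimethylundeca-5,9-dien-1-yn-1-yl]trimethylsilane
Product: 11 (5E)-6,10-dimethylundeca-5,9-dien-1-yne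
Conditions: K2CO3, MeOH, rt
Reagents that add atoms: none
Why: Base-catalysed methanolysis of the alkynyl–silicon bond (protodesilylation) leaves the alkenes untouched.

Step 6
Reactants: 11 (5E)-6,10-dimethylundeca-5,9-dien-1-yne
Product: 13 (5E)-2-iodo-6,10-dimethylundeca-1,5,9-triene, via iodovinylborane 12 (not isolated)
Conditions: B-iodo-9-borabicyclo[3.3.1]nonane (1.2 equiv), pentane, −20 to 0 °C; then AcOH, 0 °C
Reagents that add atoms: B-iodo-9-borabicyclo[3.3.1]nonane, IB1C2CCCC1CCC2
Why: Syn haloboration of the terminal alkyne (boron to the terminal carbon, iodide to the internal one) followed by protodeboronation gives the 2-iodo-1-alkene, and the reagent does not add to the trisubstituted alkenes at this temperature.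

## Fragment A (tetrahydropyran aldehyde)

Step 7
Reactants: 14 (R)-4-benzyl-1,3-oxazolidin-2-one; 15 hex-5-enoyl chloride
Product: 16 (4R)-4-benzyl-3-(hex-5-enoyl)-1,3-oxazolidin-2-one
Conditions: Et3N, 4-(dimethylamino)pyridine (10 mol%), CH2Cl2, 0 °C to rt
Reagents that add atoms: none
Why: Acyl-transfer-catalysed N-acylation of the Evans auxiliary.

Step 8
Reactants: 16 (4R)-4-benzyl-3-(hex-5-enoyl)-1,3-oxazolidin-2-one; 17 acrylonitrile
Product: 19 (4R)-4-benzyl-3-[(2S)-2-(2-cyanoethyl)hex-5-enoyl]-1,3-oxazolidin-2-one, via titanium enolate 18 (not isolated)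
Conditions: TiCl3(OiPr) (from TiCl4 and Ti(OiPr)4, 3:1), iPr2NEt, CH2Cl2, 0 °C; then 17, 0 °C to rt; aq. NH4Cl
Reagents that add atoms: none
Why: Evans auxiliary-controlled Michael addition in which the chelated Z enolate 18 adds to acrylonitrile on the face opposite the benzyl group, setting the 2S centre (later C5 of the ring) with the usual selectivity above 95:5.

Step 9
Reactants: 19 (4R)-4-benzyl-3-[(2S)-2-(2-cyanoethyl)hex-5-enoyl]-1,3-oxazolidin-2-one
Product: 20 (4S)-4-(hydroxymethyl)oct-7-enenitrile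
Conditions: LiBH4, H2O (1 equiv), Et2O, 0 °C
Reagents that add atoms: none
Why: Reductive cleavage of the imide to the primary alcohol, without epimerisation and without touching the nitrile or the alkene.

Step 10
Reactants: 20 (4S)-4-(hydroxymethyl)oct-7-enenitrile
Product: 22 (5S)-5-(but-3-en-1-yl)oxan-2-ol, via hydroxy aldehyde 21 (not isolated)
Conditions: i-Bu2AlH (2.5 equiv), CH2Cl2, −78 °C; then MeOH, 1 M aq. HCl, 0 °C
Reagents that add atoms: water, O
Why: Partial reduction of the nitrile to the aluminated imine and hydrolysis give the aldehyde, which closes at once to the six-membered lactol.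

Step 11
Reactants: 22 (5S)-5-(but-3-en-1-yl)oxan-2-ol; 5 2-(trimethylsilyl)ethyl 2-(triphenylphosphoranylidene)acetate
Product: 23 2-(trimethylsilyl)ethyl (2E,6S)-6-(hydroxymethyl)deca-2,9-dienoate
Conditions: toluene, 80 °C
Reagents that add atoms: none
Why: Wittig olefination of the open-chain aldehyde tautomer of the lactol by a stabilised ylide gives the E enoate and frees the primary alcohol.

Step 12
Reactants: 23 2-(trimethylsilyl)ethyl (2E,6S)-6-(hydroxymethyl)deca-2,9-dienoate
Product: 24 2-(trimethylsilyl)ethyl 2-[(2R,5S)-5-(but-3-en-1-yl)oxan-2-yl]acetate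
Conditions: KOtBu (20 mol%), THF, 0 °C to rt; AcOH quench
Reagents that add atoms: none
Why: Base-catalysed 6-exo intramolecular oxa-Michael addition closes the tetrahydropyran, and because the addition is reversible the chair with both substituents equatorial wins, giving the 2,5-trans ring (2R, about 9:1 expected; the minor cis isomer is separated and re-equilibrated).

Step 13
Reactants: 24 2-(trimethylsilyl)ethyl 2-[(2R,5S)-5-(but-3-en-1-yl)oxan-2-yl]acetate
Product: 26 2-(trimethylsilyl)ethyl 2-[(2R,5S)-5-(but-3-en-1-yl)oxan-2-yl]-3-(dimethylamino)propanoate, via lithium enolate 25 (not isolated)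
Conditions: LiN(iPr)2 (1.2 equiv), THF, −78 °C; then CH2=NMe2+ I−, −78 °C to rt
Reagents that add atoms: N,N-dimethylmethylideneammonium iodide, C=[N+](C)C.[I-]
Why: Mannich reaction of the ester enolate 25, kept at −78 °C so that β-alkoxide elimination does not compete; the new α centre is formed as a mixture and is destroyed in the next step.

Step 14
Reactants: 26 2-(trimethylsilyl)ethyl 2-[(2R,5S)-5-(but-3-en-1-yl)oxan-2-yl]-3-(dimethylamino)propanoate
Product: 28 2-(trimethylsilyl)ethyl 2-[(2R,5S)-5-(but-3-en-1-yl)oxan-2-yl]prop-2-enoate, via ammonium iodide 27 (not isolated)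
Conditions: MeI, CH2Cl2, rt; evaporate; then 1,8-diazabicyclo[5.4.0]undec-7-ene (DBU), CH2Cl2, 0 °C
Reagents that add atoms: none
Why: N-quaternisation followed by E1cB elimination of trimethylamine gives the α-methylene ester, the ammonium group being a much better leaving group than the ring oxygen.

Step 15
Reactants: 28 2-(trimethylsilyl)ethyl 2-[(2R,5S)-5-(but-3-en-1-yl)oxan-2-yl]prop-2-enoate
Product: 30 2-(trimethylsilyl)ethyl 2-[(2R,5R)-5-(3-oxopropyl)oxan-2-yl]prop-2-enoate, via ozonide 29 (not isolated)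
Conditions: O3/O2, CH2Cl2, −78 °C, Sudan Red 7B as end-point indicator; then PPh3, −78 °C to rt
Reagents that add atoms: ozone, [O-][O+]=O
Why: Ozonolysis with reductive work-up, in which electrophilic ozone cleaves the electron-rich monosubstituted alkene much faster than the electron-poor acrylate (the 5R label is only a priority change, the centre is untouched).

## Union and end game

Step 16
Reactants: 30 2-(trimethylsilyl)ethyl 2-[(2R,5R)-5-(3-oxopropyl)oxan-2-yl]prop-2-enoate; 13 (5E)-2-iodo-6,10-dimethylundeca-1,5,9-triene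
Product: 31 2-(trimethylsilyl)ethyl 2-[(2R,5S)-5-[(3R,7E)-3-hydroxy-8,12-dimethyl-4-methylidenetrideca-7,11-dien-1-yl]oxan-2-yl]prop-2-enoate
Conditions: CrCl2 (10 mol%), (S)-N-[2-(4-isopropyl-4,5-dihydro-1,3-oxazol-2-yl)-6-methylphenyl]methanesulfonamide (12 mol%), 1,8-bis(dimethylamino)naphthalene (12 mol%), NiCl2·(2,9-dimethyl-1,10-phenanthroline) (2 mol%), Mn (2 equiv), Cp2ZrCl2 (1.2 equiv), LiCl (2 equiv), MeCN, rt; aq. NaHCO3 work-up
Reagents that add atoms: none
Why: Catalytic asymmetric Nozaki–Hiyama–Kishi coupling in which the chiral chromium sulfonamide complex delivers the 1-substituted vinyl group to the Si face of the aldehyde, setting the 3R carbinol, while the ester, the acrylate and the trisubstituted alkenes are inert.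

Step 17
Reactants: 31 2-(trimethylsilyl)ethyl 2-[(2R,5S)-5-[(3R,7E)-3-hydroxy-8,12-dimethyl-4-methylidenetrideca-7,11-dien-1-yl]oxan-2-yl]prop-2-enoate
Product: 32 2-[(2R,5S)-5-[(3R,7E)-3-hydroxy-8,12-dimethyl-4-methylidenetrideca-7,11-dien-1-yl]oxan-2-yl]prop-2-enoic acid (CNP0197923.2)
Conditions: Bu4NF (3 equiv), THF, 0 °C to rt; dilute aq. HCl to pH 4
Reagents that add atoms: none
Why: Fluoride-induced fragmentation of the 2-silylethyl ester frees the acid without hydroxide, so the β-alkoxy acrylate, the allylic alcohol and all three stereocentres are untouched.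

## Compound list

1 | 2-(trimethylsilyl)ethanol | C[Si](C)(C)CCO | starting material
2 | bromoacetyl bromide | BrCC(Br)=O | starting material
3 | 2-(trimethylsilyl)ethyl 2-bromoacetate | C[Si](C)(C)CCOC(=O)CBr | intermediate
4 | triphenyl{2-oxo-2-[2-(trimethylsilyl)ethoxy]ethyl}phosphonium bromide | C[Si](C)(C)CCOC(=O)C[P+](c1ccccc1)(c1ccccc1)c1ccccc1.[Br-] | intermediate
5 | 2-(trimethylsilyl)ethyl 2-(triphenylphosphoranylidene)acetate | C[Si](C)(C)CCOC(=O)C=P(c1ccccc1)(c1ccccc1)c1ccccc1 | intermediate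
6 | geraniol [(2E)-3,7-dimethylocta-2,6-dien-1-ol] | OC/C=C(\C)CCC=C(C)C | starting material
7 | geranyl bromide [(2E)-1-bromo-3,7-dimethylocta-2,6-diene] | BrC/C=C(\C)CCC=C(C)C | intermediate
8 | trimethyl(prop-1-yn-1-yl)silane | CC#C[Si](C)(C)C | starting material
9 | [3-(trimethylsilyl)prop-2-yn-1-yl]lithium | [Li]CC#C[Si](C)(C)C | intermediate
10 | [(5E)-6,10-dimethylundeca-5,9-dien-1-yn-1-yl]trimethylsilane | C[Si](C)(C)C#CCC/C=C(\C)CCC=C(C)C | intermediate
11 | (5E)-6,10-dimethylundeca-5,9-dien-1-yne | C#CCC/C=C(\C)CCC=C(C)C | intermediate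
12 | 9-[(1Z,5E)-2-iodo-6,10-dimethylundeca-1,5,9-trien-1-yl]-9-borabicyclo[3.3.1]nonane | I/C(CC/C=C(\C)CCC=C(C)C)=C\B1C2CCCC1CCC2 | intermediate
13 | (5E)-2-iodo-6,10-dimethylundeca-1,5,9-triene | C=C(I)CC/C=C(\C)CCC=C(C)C | intermediate
14 | (R)-4-benzyl-1,3-oxazolidin-2-one | O=C1N[C@H](Cc2ccccc2)CO1 | starting material
15 | hex-5-enoyl chloride | C=CCCCC(Cl)=O | starting material
16 | (4R)-4-benzyl-3-(hex-5-enoyl)-1,3-oxazolidin-2-one | C=CCCCC(=O)N1[C@H](Cc2ccccc2)COC1=O | intermediate
17 | acrylonitrile | C=CC#N | starting material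
18 | dichloro(isopropoxy)titanium (Z)-enolate of 16 | C=CCC/C=C(\O[Ti](Cl)(Cl)OC(C)C)N1[C@H](Cc2ccccc2)COC1=O | intermediate
19 | (4R)-4-benzyl-3-[(2S)-2-(2-cyanoethyl)hex-5-enoyl]-1,3-oxazolidin-2-one | C=CCC[C@@H](CCC#N)C(=O)N1[C@H](Cc2ccccc2)COC1=O | intermediate
20 | (4S)-4-(hydroxymethyl)oct-7-enenitrile | C=CCC[C@@H](CCC#N)CO | intermediate
21 | (4S)-4-(hydroxymethyl)oct-7-enal | C=CCC[C@@H](CCC=O)CO | intermediate
22 | (5S)-5-(but-3-en-1-yl)oxan-2-ol (anomer mixture) | C=CCC[C@H]1CCC(O)OC1 | intermediate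
23 | 2-(trimethylsilyl)ethyl (2E,6S)-6-(hydroxymethyl)deca-2,9-dienoate | C=CCC[C@H](CO)CC/C=C/C(=O)OCC[Si](C)(C)C | intermediate
24 | 2-(trimethylsilyl)ethyl 2-[(2R,5S)-5-(but-3-en-1-yl)oxan-2-yl]acetate | C=CCC[C@H]1CC[C@H](CC(=O)OCC[Si](C)(C)C)OC1 | intermediate
25 | lithium enolate of 24 | C=CCC[C@H]1CC[C@H](C=C(O[Li])OCC[Si](C)(C)C)OC1 | intermediate
26 | 2-(trimethylsilyl)ethyl 2-[(2R,5S)-5-(but-3-en-1-yl)oxan-2-yl]-3-(dimethylamino)propanoate (both epimers at C2 of the propanoate) | C=CCC[C@H]1CC[C@H](C(CN(C)C)C(=O)OCC[Si](C)(C)C)OC1 | intermediate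
27 | {2-[(2R,5S)-5-(but-3-en-1-yl)oxan-2-yl]-3-oxo-3-[2-(trimethylsilyl)ethoxy]propyl}trimethylammonium iodide | C=CCC[C@H]1CC[C@H](C(C[N+](C)(C)C)C(=O)OCC[Si](C)(C)C)OC1.[I-] | intermediate
28 | 2-(trimethylsilyl)ethyl 2-[(2R,5S)-5-(but-3-en-1-yl)oxan-2-yl]prop-2-enoate | C=CCC[C@H]1CC[C@H](C(=C)C(=O)OCC[Si](C)(C)C)OC1 | intermediate
29 | 2-(trimethylsilyl)ethyl 2-[(2R,5R)-5-[2-(1,2,4-trioxolan-3-yl)ethyl]oxan-2-yl]prop-2-enoate | C1(OCOO1)CC[C@H]2CC[C@H](C(=C)C(=O)OCC[Si](C)(C)C)OC2 | intermediate
30 | 2-(trimethylsilyl)ethyl 2-[(2R,5R)-5-(3-oxopropyl)oxan-2-yl]prop-2-enoate | O=CCC[C@H]1CC[C@H](C(=C)C(=O)OCC[Si](C)(C)C)OC1 | intermediate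
31 | 2-(trimethylsilyl)ethyl 2-[(2R,5S)-5-[(3R,7E)-3-hydroxy-8,12-dimethyl-4-methylidenetrideca-7,11-dien-1-yl]oxan-2-yl]prop-2-enoate | C=C(CC/C=C(\C)CCC=C(C)C)[C@H](O)CC[C@H]1CC[C@H](C(=C)C(=O)OCC[Si](C)(C)C)OC1 | intermediate
32 | 2-[(2R,5S)-5-[(3R,7E)-3-hydroxy-8,12-dimethyl-4-methylidenetrideca-7,11-dien-1-yl]oxan-2-yl]prop-2-enoic acid | C=C(CC/C=C(\C)CCC=C(C)C)[C@H](O)CC[C@H]1CC[C@H](C(=C)C(=O)O)OC1 | target

## Step count and risks

Total step count: 17 (2 for fragment C, 4 for fragment B, 9 for fragment A, 2 after the union).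
Longest linear sequence: 11 steps (steps 7 to 17, from 14 and 15 to 32).

The three steps most likely to fail:

1. Step 16. The level, and for this ligand the sense, of induction on an unhindered aliphatic aldehyde may be insufficient, and the carbinol epimers are hard to separate. The fallback sets out from 30 (with 13) and comes back at 31. A ligand-free coupling (CrCl2, 4 equiv, NiCl2, 2 mol%, DMF, rt) gives the carbinol epimer mixture F1. Oxidation with Dess–Martin periodinane (NaHCO3, CH2Cl2) gives the cross-conjugated enone F2. Corey–Bakshi–Shibata reduction with (S)-1-methyl-3,3-diphenyltetrahydro-1H,3H-pyrrolo[1,2-c][1,3,2]oxazaborole and catecholborane (toluene, −78 °C) then gives 31; the 1-alkylvinyl group acts as the large substituent, so the (S)-catalyst gives the 3R alcohol.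

2. Step 13. The enolate of the β-alkoxy ester can open the ring by β-elimination (retro-oxa-Michael), losing material and C2 integrity. The fallback sets out from 22 and comes back at 28, replacing steps 11 to 14 without any ester enolate. Condensation of 22 with Meldrum's acid (L-proline cat., MeCN, rt) gives the alkylidene Meldrum's acid F3, which closes in the flask by the same reversible intramolecular oxa-Michael addition to the trans tetrahydropyranyl Meldrum's acid F4. Heating F4 with CH2=NMe2+ I− in 2-(trimethylsilyl)ethanol/THF (65 °C) gives the Mannich adduct F5, which undergoes alcoholysis and decarboxylative loss of dimethylamine to give 28.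

3. Step 6. The Lewis acidic boron iodide, or HI formed from it, may attack the trisubstituted alkenes of the 1,5-diene (hydroiodination or cation–olefin cyclisation). The fallback sets out from 11 and comes back at 13. Nickel-catalysed α-selective hydroalumination (NiCl2[Ph2P(CH2)3PPh2], 3 mol%, i-Bu2AlH, THF, rt) gives the 2-alumino-1-alkene F6, and iodinolysis (I2, THF, −78 °C) gives 13.

Further compounds
F1 | step 16 | 2-(trimethylsilyl)ethyl 2-[(2R,5S)-5-[(3RS,7E)-3-hydroxy-8,12-dimethyl-4-methylidenetrideca-7,11-dien-1-yl]oxan-2-yl]prop-2-enoate (carbinol epimer mixture) | C=C(CC/C=C(\C)CCC=C(C)C)C(O)CC[C@H]1CC[C@H](C(=C)C(=O)OCC[Si](C)(C)C)OC1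
F2 | step 16 | 2-(trimethylsilyl)ethyl 2-[(2R,5R)-5-[(7E)-8,12-dimethyl-4-methylidene-3-oxotrideca-7,11-dien-1-yl]oxan-2-yl]prop-2-enoate | C=C(CC/C=C(\C)CCC=C(C)C)C(=O)CC[C@H]1CC[C@H](C(=C)C(=O)OCC[Si](C)(C)C)OC1
F3 | step 13 | 5-[(4S)-4-(hydroxymethyl)oct-7-en-1-ylidene]-2,2-dimethyl-1,3-dioxane-4,6-dione | C=CCC[C@H](CO)CCC=C1C(=O)OC(C)(C)OC1=O
F4 | step 13 | 5-[(2R,5S)-5-(but-3-en-1-yl)oxan-2-yl]-2,2-dimethyl-1,3-dioxane-4,6-dione | C=CCC[C@H]1CC[C@H](C2C(=O)OC(C)(C)OC2=O)OC1
F5 | step 13 | 5-[(2R,5S)-5-(but-3-en-1-yl)oxan-2-yl]-5-[(dimethylamino)methyl]-2,2-dimethyl-1,3-dioxane-4,6-dione | C=CCC[C@H]1CC[C@H](C2(CN(C)C)C(=O)OC(C)(C)OC2=O)OC1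
F6 | step 6 | [(5E)-6,10-dimethylundeca-1,5,9-trien-2-yl]bis(2-methylpropyl)alumane | C=C(CC/C=C(\C)CCC=C(C)C)[Al](CC(C)C)CC(C)C
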